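**Retrosynthetic overview**
1. Target 18 ⇐ 17 ⇐ 16 by hydrogenolysis of four benzyl ethers and reductive removal of two pivalates. 16 is cut at the interflavan C4–C8 bond into the 4-methoxyflavan 12 (upper unit) and tetra-O-benzyl-(+)-catechin 14 (lower unit, chiral pool, brings both of its stereocentres).
2. 12 ⇐ flavan 10 by benzylic oxidation at C4. 10 is cut at the aryl ether bond O1–C8a of ring C, back to the open-chain (S)-1,3-diarylpropan-1-ol 6, whose ring A is a plain 4-hydroxyphenyl group.
3. Enabling feature: in the upper unit the free C7–OH of ring A stands para to C4a (the carbon carrying the C4–C3–C2 chain) and meta to C8a. Dearomatisation of this p-alkylphenol at C4a therefore makes C8a the β-carbon of a cyclohexadienone, within six-ring reach of the C2 oxygen, and loss of water restores ring A with the resorcinol pattern.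
4. 6 ⇐ ketone 5 (asymmetric transfer hydrogenation sets C2) ⇐ chalcone 4 ⇐ acetophenone 2 + 4-hydroxybenzaldehyde 3. C4 is relayed from C2 by pseudo-axial attack on the flavan-4-yl cation 15 in step 8.
5. Ring order: rings A and B are bought as benzene rings, ring C is closed in step 5, the three rings of the lower unit come intact with catechin, and the two units are joined in step 8.

Key step: step 5

Assumption: 12 is drawn as the expected 2,4-trans (4R) epimer and 9 as one cis-fused diastereomer; in both cases the other isomer converges on the same next species (cation 15 from either epimer of 12, flavan 10 from either isomer of 9), so these ratios do not matter.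

**Step 1**
Reactants: 1 3',4'-dihydroxyacetophenone
Product: 2 3',4'-bis(pivaloyloxy)acetophenone
Conditions: PivCl (2.4 equiv), Et3N, DMAP (cat.), CH2Cl2, 0 °C to rt
Reagents that add atoms: pivaloyl chloride, CC(C)(C)C(=O)Cl
Why: DMAP-catalysed O-acylation of both phenols; the pivalates make ring B electron-poor, so the later benzylic C2–O bond cannot ionise in acid, and they survive every step up to step 9.

**Step 2**
Reactants: 2 3',4'-bis(pivaloyloxy)acetophenone; 3 4-hydroxybenzaldehyde
Product: 4 (E)-1-[3,4-bis(pivaloyloxy)phenyl]-3-(4-hydroxyphenyl)prop-2-en-1-one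
Conditions: BF3·OEt2 (0.5 equiv), 1,4-dioxane, rt
Reagents that add atoms: none
Why: Lewis acid-promoted Claisen–Schmidt (aldol) condensation, chosen over base because it spares the aryl esters and tolerates the free phenol; the E-enone should form under thermodynamic control.

**Step 3**
Reactants: 4 (E)-1-[3,4-bis(pivaloyloxy)phenyl]-3-(4-hydroxyphenyl)prop-2-en-1-one
Product: 5 1-[3,4-bis(pivaloyloxy)phenyl]-3-(4-hydroxyphenyl)propan-1-one
Conditions: H2 (1 atm), 10% Pd/C, Ph2S (cat.), EtOAc, rt
Reagents that add atoms: none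
Why: Chemoselective catalytic hydrogenation of the enone C=C; the sulfide-poisoned palladium on carbon should stop at the saturated aryl ketone.

**Step 4**
Reactants: 5 1-[3,4-bis(pivaloyloxy)phenyl]-3-(4-hydroxyphenyl)propan-1-one
Product: 6 (S)-1-[3,4-bis(pivaloyloxy)phenyl]-3-(4-hydroxyphenyl)propan-1-ol
Conditions: RuCl(p-cymene)[(S,S)-TsDPEN] (1 mol %), HCO2H/Et3N (5:2), EtOAc, 30 °C
Reagents that add atoms: none
Why: Noyori–Ikariya asymmetric transfer hydrogenation of an aryl alkyl ketone; the (S,S)-ligand should deliver hydride to the Re face and set the (S)-carbinol (future C2) by catalyst control.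

**Step 5**
Reactants: 6 (S)-1-[3,4-bis(pivaloyloxy)phenyl]-3-(4-hydroxyphenyl)propan-1-ol
Product: 10 (2S)-2-[3,4-bis(pivaloyloxy)phenyl]chroman-7-ol, via hydroperoxydienone 7 (not isolated), via quinol 8 (not isolated), via bicyclic enone 9 (not isolated)
Conditions: O2 (1 atm), methylene blue (1 mol %), NaHCO3, MeCN/H2O (9:1), white LED, 0 °C; Me2S, 0 °C to rt; solvent switch to toluene, TsOH·H2O (0.3 equiv), 80 °C, dilute (one telescoped operation, no intermediate purified)
Reagents that add atoms: none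
Why: Proposed new method: singlet oxygen adds to the phenol(ate) of ring A at the carbon para to the OH (future C4a) to give hydroperoxide 7, Me2S reduces it to p-quinol 8, and under TsOH the C2 hydroxyl adds to the dienone β-carbon (future C8a) to give 9, whose enol loses the tertiary C4a–OH and the C8a–H as water and rearomatises to 10, so that the net change is a dehydrogenative C–H etherification meta to the phenol. The closest known reaction types are the singlet-oxygen dearomatisation of p-alkylphenols to p-quinols, their intramolecular oxa-Michael cyclisation, and the acid-induced conjugate addition–dehydration of p-quinols to meta-substituted phenols; what is new is their union into a chroman-forming aryl C–O cascade. Ring C is closed in a 6-exo-trig oxa-Michael mode. No lasting stereocentre is created (C4a and C8a of 9 are erased on aromatisation), and C2, set in step 4, takes no part in bond making or breaking. The step needs oxygen to attack C8a and not C4a, which is secured because singlet oxygen never generates a phenoxonium ion (the species that would be trapped as a five-membered spiro ether), the two dienone β-carbons are equivalent, and attack at any other carbon would give a four-membered ring. It also needs C2 to resist ionisation in hot acid, which the two pivalates secure by making ring B electron-poor, and for the same reason ring B is not touched by singlet oxygen.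

**Step 6**
Reactants: 10 (2S)-2-[3,4-bis(pivaloyloxy)phenyl]chroman-7-ol
Product: 12 (2S,4R)-2-[3,4-bis(pivaloyloxy)phenyl]-4-methoxychroman-7-ol, via quinone methide 11 (not isolated)
Conditions: DDQ (1.05 equiv), CH2Cl2/MeOH (4:1), 0 °C; used without chromatography
Reagents that add atoms: methanol, CO
Why: DDQ dehydrogenation of a p-alkylphenol (hydride abstraction at C4, para to the 7-OH) to the neutral p-quinone methide, followed by 1,6-addition of methanol, which should enter pseudo-axially anti to the equatorial C2 aryl group.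

**Step 7**
Reactants: 13 (+)-catechin
Product: 14 5,7,3',4'-tetra-O-benzyl-(+)-catechin
Conditions: BnBr (4.4 equiv), K2CO3, DMF, 0 °C to rt, argon
Reagents that add atoms: benzyl bromide, BrCc1ccccc1
Why: Williamson etherification of the four phenols, which are far more acidic than the secondary 3-OH, so the alcohol should stay free and both stereocentres are untouched.

**Step 8**
Reactants: 12 (2S,4R)-2-[3,4-bis(pivaloyloxy)phenyl]-4-methoxychroman-7-ol; 14 5,7,3',4'-tetra-O-benzyl-(+)-catechin (3 equiv)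
Product: 16 (2S,4R)-7-hydroxy-3',4'-bis(pivaloyloxy)flavan-(4→8)-5,7,3',4'-tetra-O-benzyl-(+)-catechin, via flavan-4-yl cation 15 (not isolated)
Conditions: TMSOTf (0.3 equiv), CH2Cl2, −78 to −40 °C; then aqueous NaHCO3
Reagents that add atoms: none
Why: Lewis acid ionisation of the p-hydroxybenzylic methyl ether expels methanol and gives the 7-hydroxyflavan-4-ylium ion 15 (a benzylic cation stabilised by the para 7-OH, distinct from the neutral quinone methide of step 6), which C8 of 14 (the more accessible nucleophilic carbon of the protected catechin ring A) captures in a Friedel–Crafts alkylation; under kinetic control the nucleophile should enter pseudo-axially, anti to the equatorial C2 aryl group, so C2 (S) relays into C4 (R) and the 2,4-trans interflavan bond results.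

**Step 9**
Reactants: 16 (2S,4R)-7-hydroxy-3',4'-bis(pivaloyloxy)flavan-(4→8)-5,7,3',4'-tetra-O-benzyl-(+)-catechin
Product: 17 (2S,4R)-7,3',4'-trihydroxyflavan-(4→8)-5,7,3',4'-tetra-O-benzyl-(+)-catechin
Conditions: i-Bu2AlH (DIBAL-H, 8 equiv), CH2Cl2, −78 °C; aqueous potassium sodium tartrate
Reagents that add atoms: none
Why: Reductive cleavage of the two aryl pivalates at low temperature under non-basic conditions, so neither flavan C2 centre can epimerise through a ring-B quinone methide; benzyl ethers are inert.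

**Step 10**
Reactants: 17 (2S,4R)-7,3',4'-trihydroxyflavan-(4→8)-5,7,3',4'-tetra-O-benzyl-(+)-catechin
Product: 18 (2S,4R)-7,3',4'-trihydroxyflavan-(4→8)-(+)-catechin (target)
Conditions: H2 (1 atm), Pd(OH)2/C, THF/MeOH (1:1), rt
Reagents that add atoms: none
Why: Catalytic hydrogenolysis of the four O-benzyl ethers under neutral conditions, which should leave the diarylmethine C4–C8 bond and the cyclic benzylic C2–O bonds intact.

**Compound list**
1 | 3',4'-dihydroxyacetophenone | CC(=O)c1ccc(O)c(O)c1 | starting material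
2 | 3',4'-bis(pivaloyloxy)acetophenone | CC(=O)c1ccc(OC(=O)C(C)(C)C)c(OC(=O)C(C)(C)C)c1 | intermediate
3 | 4-hydroxybenzaldehyde | O=Cc1ccc(O)cc1 | starting material
4 | (E)-1-[3,4-bis(pivaloyloxy)phenyl]-3-(4-hydroxyphenyl)prop-2-en-1-one | O=C(/C=C/c1ccc(O)cc1)c1ccc(OC(=O)C(C)(C)C)c(OC(=O)C(C)(C)C)c1 | intermediate
5 | 1-[3,4-bis(pivaloyloxy)phenyl]-3-(4-hydroxyphenyl)propan-1-one | O=C(CCc1ccc(O)cc1)c1ccc(OC(=O)C(C)(C)C)c(OC(=O)C(C)(C)C)c1 | intermediate
6 | (S)-1-[3,4-bis(pivaloyloxy)phenyl]-3-(4-hydroxyphenyl)propan-1-ol | O[C@H](c1ccc(OC(=O)C(C)(C)C)c(OC(=O)C(C)(C)C)c1)CCc1ccc(O)cc1 | intermediate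
7 | 4-hydroperoxy-4-[(3S)-3-hydroxy-3-(3,4-bis(pivaloyloxy)phenyl)propyl]cyclohexa-2,5-dien-1-one | OOC1(CC[C@H](O)c2ccc(OC(=O)C(C)(C)C)c(OC(=O)C(C)(C)C)c2)C=CC(=O)C=C1 | intermediate (not isolated)
8 | 4-hydroxy-4-[(3S)-3-hydroxy-3-(3,4-bis(pivaloyloxy)phenyl)propyl]cyclohexa-2,5-dien-1-one | OC1(CC[C@H](O)c2ccc(OC(=O)C(C)(C)C)c(OC(=O)C(C)(C)C)c2)C=CC(=O)C=C1 | intermediate (not isolated)
9 | (2S)-2-[3,4-bis(pivaloyloxy)phenyl]-4a-hydroxy-2,3,4,4a,8,8a-hexahydro-7H-chromen-7-one, cis-fused, H-2, H-8a and 4a-OH on one face | O=C1C=C[C@@]2(O)CC[C@@H](c3ccc(OC(=O)C(C)(C)C)c(OC(=O)C(C)(C)C)c3)O[C@H]2C1 | intermediate (not isolated)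
10 | (2S)-2-[3,4-bis(pivaloyloxy)phenyl]chroman-7-ol | Oc1ccc2c(c1)O[C@H](c1ccc(OC(=O)C(C)(C)C)c(OC(=O)C(C)(C)C)c1)CC2 | intermediate
11 | (2S)-2-[3,4-bis(pivaloyloxy)phenyl]-2,3-dihydro-7H-chromen-7-one (p-quinone methide) | O=C1C=CC2=CC[C@@H](c3ccc(OC(=O)C(C)(C)C)c(OC(=O)C(C)(C)C)c3)OC2=C1 | intermediate (not isolated)
12 | (2S,4R)-2-[3,4-bis(pivaloyloxy)phenyl]-4-methoxychroman-7-ol (2,4-trans) | Oc1ccc2c(c1)O[C@H](c1ccc(OC(=O)C(C)(C)C)c(OC(=O)C(C)(C)C)c1)C[C@H]2OC | intermediate
13 | (+)-catechin, (2R,3S) | Oc1cc(O)c2c(c1)O[C@H](c1ccc(O)c(O)c1)[C@@H](O)C2 | starting material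
14 | 5,7,3',4'-tetra-O-benzyl-(+)-catechin, (2R,3S) | C(Oc1cc(OCc2ccccc2)c2c(c1)O[C@H](c1ccc(OCc3ccccc3)c(OCc3ccccc3)c1)[C@@H](O)C2)c1ccccc1 | intermediate
15 | (2S)-2-[3,4-bis(pivaloyloxy)phenyl]-7-hydroxychroman-4-ylium (flavan-4-yl cation, the O-protonated form of 11) | Oc1ccc2c(c1)O[C@H](c1ccc(OC(=O)C(C)(C)C)c(OC(=O)C(C)(C)C)c1)C[CH+]2 | intermediate (not isolated)
16 | (2S,4R)-7-hydroxy-3',4'-bis(pivaloyloxy)flavan-(4→8)-5,7,3',4'-tetra-O-benzyl-(+)-catechin | Oc1ccc2c(c1)O[C@H](c1ccc(OC(=O)C(C)(C)C)c(OC(=O)C(C)(C)C)c1)C[C@H]2c1c(OCc2ccccc2)cc(OCc2ccccc2)c2c1O[C@H](c1ccc(OCc3ccccc3)c(OCc3ccccc3)c1)[C@@H](O)C2 | intermediate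
17 | (2S,4R)-7,3',4'-trihydroxyflavan-(4→8)-5,7,3',4'-tetra-O-benzyl-(+)-catechin | Oc1ccc2c(c1)O[C@H](c1ccc(O)c(O)c1)C[C@H]2c1c(OCc2ccccc2)cc(OCc2ccccc2)c2c1O[C@H](c1ccc(OCc3ccccc3)c(OCc3ccccc3)c1)[C@@H](O)C2 | intermediate
18 | (2S,4R)-7,3',4'-trihydroxyflavan-(4→8)-(+)-catechin; upper unit 2S,4R (2,4-trans), lower unit 2R,3S | Oc1ccc2c(c1)O[C@H](c1ccc(O)c(O)c1)C[C@H]2c1c(O)cc(O)c2c1O[C@H](c1ccc(O)c(O)c1)[C@@H](O)C2 | target

Total steps: 10. Longest linear sequence: 9 (steps 1–6 and 8–10; step 7 is a one-step branch).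

**Steps most likely to fail**

Step 5 (key step). The acid stage may stall at bicyclic enone 9 because its enolisation is slow, or quinol 8 may be diverted into the acid-induced 1,2-alkyl shift of quinols before dehydrative rearomatisation; the product phenol may also add to unreacted dienone. The fallback uses known chemistry, sets out from ketone 2 and returns at 10. 2-Bromo-4-hydroxybenzaldehyde F1 (bought) is O-benzylated (BnBr, K2CO3, DMF) to 4-(benzyloxy)-2-bromobenzaldehyde F2, which is condensed with 2 (BF3·OEt2, dioxane) to (E)-3-[4-(benzyloxy)-2-bromophenyl]-1-[3,4-bis(pivaloyloxy)phenyl]prop-2-en-1-one F3. Hydrogenation of the enone C=C with RhCl(PPh3)3 and H2, which spares the aryl bromide and the benzyl ether, gives 3-[4-(benzyloxy)-2-bromophenyl]-1-[3,4-bis(pivaloyloxy)phenyl]propan-1-one F4. The transfer hydrogenation of step 4 gives (S)-3-[4-(benzyloxy)-2-bromophenyl]-1-[3,4-bis(pivaloyloxy)phenyl]propan-1-ol F5. A palladium-catalysed intramolecular Buchwald–Hartwig etherification (Pd(OAc)2, 2-(di-tert-butylphosphino)-1,1'-binaphthyl, K3PO4, toluene, 70 °C) closes the same O1–C8a bond without touching C2 and gives (2S)-7-(benzyloxy)-2-[3,4-bis(pivaloyloxy)phenyl]chroman F6. Hydrogenolysis of its single benzyl ether (H2, Pd/C, EtOAc) returns to 10.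

Step 6. The phenol may be over-oxidised to the C4 ketone, and the unsubstituted quinone methide 11 may oligomerise before methanol captures it; the labile ether 12 may also lose methanol on handling. The fallback sets out from 10 and returns at 16, making the over-oxidation product the isolated intermediate. DDQ (2.2 equiv) in 1,4-dioxane/H2O takes 10 to (2S)-2-[3,4-bis(pivaloyloxy)phenyl]-7-hydroxychroman-4-one F7. Luche reduction (NaBH4, CeCl3·7H2O, MeOH/THF, −20 °C) gives the 2,4-cis alcohol (2S,4S)-2-[3,4-bis(pivaloyloxy)phenyl]chroman-4,7-diol F8. This flavan-4-ol is ionised directly in the presence of 14 (TMSOTf cat., CH2Cl2, −78 °C), with loss of water in place of methanol, and the same Friedel–Crafts capture at C8 of 14 gives 16.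

Step 8. The phenolic electrophile may self-condense through its own ring A, the product may be alkylated again, and acid-induced reversal of the coupling may erode the trans selectivity. The fallback sets out from 12 and returns at 17, replacing the self-nucleophilic phenol by a non-nucleophilic aryl ester. Acylation of 12 (PivCl, Et3N, DMAP) gives (2S,4R)-2-[3,4-bis(pivaloyloxy)phenyl]-4-methoxychroman-7-yl pivalate F9. Its TMSOTf-mediated Friedel–Crafts coupling with 14 gives (2S,4R)-7,3',4'-tris(pivaloyloxy)flavan-(4→8)-5,7,3',4'-tetra-O-benzyl-(+)-catechin F10. DIBAL-H at −78 °C removes all three pivalates and gives 17.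

**Further compounds**
F1 | step 5 | 2-bromo-4-hydroxybenzaldehyde (bought) | O=Cc1ccc(O)cc1Br
F2 | step 5 | 4-(benzyloxy)-2-bromobenzaldehyde | O=Cc1ccc(OCc2ccccc2)cc1Br
F3 | step 5 | (E)-3-[4-(benzyloxy)-2-bromophenyl]-1-[3,4-bis(pivaloyloxy)phenyl]prop-2-en-1-one | O=C(/C=C/c1ccc(OCc2ccccc2)cc1Br)c1ccc(OC(=O)C(C)(C)C)c(OC(=O)C(C)(C)C)c1
F4 | step 5 | 3-[4-(benzyloxy)-2-bromophenyl]-1-[3,4-bis(pivaloyloxy)phenyl]propan-1-one | O=C(CCc1ccc(OCc2ccccc2)cc1Br)c1ccc(OC(=O)C(C)(C)C)c(OC(=O)C(C)(C)C)c1
F5 | step 5 | (S)-3-[4-(benzyloxy)-2-bromophenyl]-1-[3,4-bis(pivaloyloxy)phenyl]propan-1-ol | O[C@H](c1ccc(OC(=O)C(C)(C)C)c(OC(=O)C(C)(C)C)c1)CCc1ccc(OCc2ccccc2)cc1Br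
F6 | step 5 | (2S)-7-(benzyloxy)-2-[3,4-bis(pivaloyloxy)phenyl]chroman | C(Oc1ccc2c(c1)O[C@H](c1ccc(OC(=O)C(C)(C)C)c(OC(=O)C(C)(C)C)c1)CC2)c1ccccc1
F7 | step 6 | (2S)-2-[3,4-bis(pivaloyloxy)phenyl]-7-hydroxychroman-4-one | O=C1C[C@@H](c2ccc(OC(=O)C(C)(C)C)c(OC(=O)C(C)(C)C)c2)Oc2cc(O)ccc21
F8 | step 6 | (2S,4S)-2-[3,4-bis(pivaloyloxy)phenyl]chroman-4,7-diol (2,4-cis) | Oc1ccc2c(c1)O[C@H](c1ccc(OC(=O)C(C)(C)C)c(OC(=O)C(C)(C)C)c1)C[C@@H]2O
F9 | step 8 | (2S,4R)-2-[3,4-bis(pivaloyloxy)phenyl]-4-methoxychroman-7-yl pivalate | CC(C)(C)C(=O)Oc1ccc2c(c1)O[C@H](c1ccc(OC(=O)C(C)(C)C)c(OC(=O)C(C)(C)C)c1)C[C@H]2OC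
F10 | step 8 | (2S,4R)-7,3',4'-tris(pivaloyloxy)flavan-(4→8)-5,7,3',4'-tetra-O-benzyl-(+)-catechin | CC(C)(C)C(=O)Oc1ccc2c(c1)O[C@H](c1ccc(OC(=O)C(C)(C)C)c(OC(=O)C(C)(C)C)c1)C[C@H]2c1c(OCc2ccccc2)cc(OCc2ccccc2)c2c1O[C@H](c1ccc(OCc3ccccc3)c(OCc3ccccc3)c1)[C@@H](O)C2
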